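The ten-membered carbocycle is disconnected at C9–C10 (germacrane numbering), the sp3–sp2 bond where the C9 methylene meets the E-configured trisubstituted C1=C10 alkene; this feature lets the alkene geometry be fixed beforehand in an acyclic vinyl iodide. In one operation the key step hydroborates a terminal C8=C9 vinyl group and couples the resulting C9 alkylborane with the C10 iodide under palladium catalysis, closing the ring with retention of geometry and delivering the target itself. Its precursor is an acyclic (E)-vinyl iodide that already holds the C3, C4, C5, C6 and C7 stereocentres, the C4–C5 epoxide, the C6 acetate and the C3 senecioate.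

Key step: step 12

Remark on numbering: atoms are numbered as in the germacrane skeleton of the target: C1=C10 ring alkene, C2 methylene, C3 senecioate carbon, C4–C5 epoxide, C6 acetate carbon, C7 isopropyl-bearing carbon, C8 and C9 methylenes.

Assumption: the facial preferences of (S)-TRIP (Si face of the enal), of the D-(−)-tartrate titanium catalyst and of the (−)-α-pinene-derived allylborane (Re face of the aldehyde) are taken from the established behaviour of these reagents with simpler aldehydes and allylic alcohols.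

Step 1
Reactants: 1 (E)-4-acetoxy-2-methylbut-2-enal; 2 allenylboronic acid pinacol ester
Product: 4 (2E,4S)-4-hydroxy-3-methylhept-2-en-6-yn-1-yl acetate, via pinacol borate ester 3 (not isolated)
Conditions: 2 (1.5 equiv), (S)-TRIP [(S)-3,3′-bis(2,4,6-triisopropylphenyl)-1,1′-binaphthyl-2,2′-diyl hydrogen phosphate] (10 mol %), 4 Å MS, toluene, −20 °C; aq NaHCO3
Reagents that add atoms: none
Why: Chiral phosphoric acid catalysed propargylation, an SE2′ addition of the allenylboronate through a closed six-membered transition state in which the catalyst binds the boronate oxygen and the formyl hydrogen and should steer the propargyl group to the Si face of the enal, setting C3 as S while the acetate stays inert.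

Step 2
Reactants: 4 (2E,4S)-4-hydroxy-3-methylhept-2-en-6-yn-1-yl acetate
Product: 5 (2E,4S)-4-[(tert-butyldimethylsilyl)oxy]-3-methylhept-2-en-6-yn-1-yl acetate
Conditions: TBSCl, imidazole, DMF, rt
Reagents that add atoms: tert-butyldimethylsilyl chloride, CC(C)(C)[Si](C)(C)Cl
Why: Imidazole-promoted silylation of the secondary alcohol, chosen because the silyl ether withstands the organolithium, zirconium hydride, titanium peroxide and borane reagents of steps 3 to 8 and can later be removed beside an acetate; no stereocentre is touched.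

Step 3
Reactants: 5 (2E,4S)-4-[(tert-butyldimethylsilyl)oxy]-3-methylhept-2-en-6-yn-1-yl acetate
Product: 6 (2E,4S)-4-[(tert-butyldimethylsilyl)oxy]-3-methylhept-2-en-6-yn-1-ol
Conditions: K2CO3 (0.2 equiv), MeOH, 0 °C → rt
Reagents that add atoms: none
Why: Base-catalysed transesterification (methanolysis) of the primary acetate frees the allylic alcohol that later directs the epoxidation, while the silyl ether and the terminal alkyne are stable and the E alkene keeps O6 too far from O3 for silyl migration.

Step 4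
Reactants: 6 (2E,4S)-4-[(tert-butyldimethylsilyl)oxy]-3-methylhept-2-en-6-yn-1-ol
Product: 8 (2E,4S)-4-[(tert-butyldimethylsilyl)oxy]-3-methyloct-2-en-6-yn-1-ol, via dilithio alkoxide acetylide 7 (not isolated)
Conditions: n-BuLi (2.1 equiv), THF, −78 → −20 °C; MeI (1.1 equiv), −78 → 0 °C; H2O
Reagents that add atoms: iodomethane, CI
Why: Alkylation of a lithium acetylide, in which two equivalents of base give the alkoxide–acetylide 7 and, in tetrahydrofuran at low temperature, only the acetylide carbon is nucleophilic enough for iodomethane, so the C10 methyl group is installed without O-methylation.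

Step 5
Reactants: 8 (2E,4S)-4-[(tert-butyldimethylsilyl)oxy]-3-methyloct-2-en-6-yn-1-ol
Product: 10 (2E,4S,6E)-4-[(tert-butyldimethylsilyl)oxy]-7-iodo-3-methylocta-2,6-dien-1-ol, via alkenylzirconocene chloride 9 (not isolated)
Conditions: Cp2Zr(H)Cl (3 equiv), THF, rt → 45 °C; I2, THF, −78 → 0 °C; aq Na2S2O3
Reagents that add atoms: iodine, II
Why: Hydrozirconation–iodination, in which Cp2Zr(H)Cl adds syn across the alkyne and, with excess hydride and gentle warming, equilibrates to the isomer with zirconium on the less hindered methyl-bearing C10, and iodinolysis of the C–Zr bond with retention then gives the (E)-iodide (iodine trans to C2), the trisubstituted C4=C5 alkene being inert and one equivalent of hydride being consumed by the hydroxyl group.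

Step 6
Reactants: 10 (2E,4S,6E)-4-[(tert-butyldimethylsilyl)oxy]-7-iodo-3-methylocta-2,6-dien-1-ol
Product: 11 [(2R,3S)-3-{(1S,3E)-1-[(tert-butyldimethylsilyl)oxy]-4-iodopent-3-en-1-yl}-3-methyloxiran-2-yl]methanol
Conditions: Ti(OiPr)4 (0.2 equiv), D-(−)-diisopropyl tartrate (0.24 equiv), t-BuOOH (2 equiv, decane), 4 Å MS, CH2Cl2, −20 °C
Reagents that add atoms: tert-butyl hydroperoxide, CC(C)(C)OO
Why: Katsuki–Sharpless asymmetric epoxidation, in which the titanium tartrate complex binds the primary allylic alcohol and the D-(−)-tartrate delivers oxygen to the face of the (E)-C4=C5 alkene that gives the trans epoxide with the C4 and C5 configurations of the target (the sense opposite to that by which L-(+)-tartrate converts geraniol into its (2S,3S)-epoxide), under reagent control that should override the C3 silyl ether, while the vinyl iodide alkene, which has no allylic hydroxyl, is not touched.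

Step 7
Reactants: 11 [(2R,3S)-3-{(1S,3E)-1-[(tert-butyldimethylsilyl)oxy]-4-iodopent-3-en-1-yl}-3-methyloxiran-2-yl]methanol
Product: 12 (2S,3S)-3-{(1S,3E)-1-[(tert-butyldimethylsilyl)oxy]-4-iodopent-3-en-1-yl}-3-methyloxirane-2-carbaldehyde
Conditions: TEMPO (10 mol %), PhI(OAc)2 (1.2 equiv), CH2Cl2, rt
Reagents that add atoms: none
Why: Oxoammonium (TEMPO) oxidation of the primary alcohol to the aldehyde under near-neutral conditions, which should leave the epoxide, the configuration at C5 and the vinyl iodide untouched; the aldehyde is used without purification.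

Step 8
Reactants: 12 (2S,3S)-3-{(1S,3E)-1-[(tert-butyldimethylsilyl)oxy]-4-iodopent-3-en-1-yl}-3-methyloxirane-2-carbaldehyde; 13 trans-4-methylpent-2-ene
Product: 18 (1R,2R)-1-[(2R,3S)-3-{(1S,3E)-1-[(tert-butyldimethylsilyl)oxy]-4-iodopent-3-en-1-yl}-3-methyloxiran-2-yl]-2-(propan-2-yl)but-3-en-1-ol, via allylpotassium 14 (not isolated), via potassium methoxyborate 15 (not isolated), via allylborane 16 (not isolated), via borinate 17 (not isolated)
Conditions: 13 (2.5 equiv), KOtBu (1.3 equiv), n-BuLi (1.3 equiv), THF, −78 → −50 → −78 °C; (+)-Ipc2BOMe [(+)-B-methoxydiisopinocampheylborane, from (−)-α-pinene] (1.5 equiv), −78 °C; BF3·OEt2 (1.7 equiv), −78 °C; 12, THF, −78 °C; NaBO3·4H2O, THF/H2O, rt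
Reagents that add atoms: none
Why: Reagent-controlled allylboration of Brown type through a closed chair transition state, in which the E geometry of allylborane 16 places the isopropyl group equatorial and gives the 6,7-anti relationship while the isopinocampheyl groups derived from (−)-α-pinene direct C7 to the Re face of the aldehyde, setting C6 as R and C7 as R; this sense should coincide with the usual non-chelation preference of an α,β-epoxy aldehyde for the anti epoxy alcohol, and the perborate work-up avoids strong base near the epoxide.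

Step 9
Reactants: 18 (1R,2R)-1-[(2R,3S)-3-{(1S,3E)-1-[(tert-butyldimethylsilyl)oxy]-4-iodopent-3-en-1-yl}-3-methyloxiran-2-yl]-2-(propan-2-yl)but-3-en-1-ol
Product: 19 (1R,2R)-1-[(2R,3S)-3-{(1S,3E)-1-[(tert-butyldimethylsilyl)oxy]-4-iodopent-3-en-1-yl}-3-methyloxiran-2-yl]-2-(propan-2-yl)but-3-en-1-yl acetate
Conditions: Ac2O, pyridine, DMAP (0.1 equiv), CH2Cl2, rt
Reagents that add atoms: acetic anhydride, CC(=O)OC(C)=O
Why: Nucleophilic-catalysed (DMAP) acylation of the hindered secondary C6 alcohol with acetic anhydride, with retention at C6 and no effect on the silyl ether, the epoxide or the two alkenes.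

Step 10
Reactants: 19 (1R,2R)-1-[(2R,3S)-3-{(1S,3E)-1-[(tert-butyldimethylsilyl)oxy]-4-iodopent-3-en-1-yl}-3-methyloxiran-2-yl]-2-(propan-2-yl)but-3-en-1-yl acetate
Product: 20 (1R,2R)-1-{(2R,3R)-3-[(1S,3E)-1-hydroxy-4-iodopent-3-en-1-yl]-3-methyloxiran-2-yl}-2-(propan-2-yl)but-3-en-1-yl acetate
Conditions: Bu4NF, AcOH (1:1), THF, 0 °C → rt
Reagents that add atoms: none
Why: Fluoride-induced cleavage of the silyl ether, driven by Si–F bond formation and buffered with acetic acid so that the liberated C3 alkoxide is protonated at once, which should prevent acetate migration, epoxide migration of the Payne type and elimination at the vinyl iodide.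

Step 11
Reactants: 20 (1R,2R)-1-{(2R,3R)-3-[(1S,3E)-1-hydroxy-4-iodopent-3-en-1-yl]-3-methyloxiran-2-yl}-2-(propan-2-yl)but-3-en-1-yl acetate; 21 3-methylbut-2-enoyl chloride
Product: 22 (1S,3E)-1-{(2R,3R)-3-[(1R,2R)-1-(acetyloxy)-2-(propan-2-yl)but-3-en-1-yl]-2-methyloxiran-2-yl}-4-iodopent-3-en-1-yl 3-methylbut-2-enoate
Conditions: 21 (2 equiv), pyridine, DMAP (0.2 equiv), CH2Cl2, 0 °C → rt
Reagents that add atoms: none
Why: DMAP-catalysed esterification with the acid chloride in the presence of the weak base pyridine acylates the C3 alcohol with retention and should avoid the vinylketene pathway that stronger amine bases open and that would move the double bond out of conjugation.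

Step 12
Reactants: 22 (1S,3E)-1-{(2R,3R)-3-[(1R,2R)-1-(acetyloxy)-2-(propan-2-yl)but-3-en-1-yl]-2-methyloxiran-2-yl}-4-iodopent-3-en-1-yl 3-methylbut-2-enoate
Product: 24 (1R,2S,4E,8S,9R,10R)-9-(acetyloxy)-1,5-dimethyl-8-(propan-2-yl)-11-oxabicyclo[8.1.0]undec-4-en-2-yl 3-methylbut-2-enoate (target CNP0267399.1), via C9 alkylborane 23 (not isolated)
Conditions: 9-BBN (1.5 equiv), THF, 0 °C → rt; H2O; then slow addition (10 h) to Pd(dppf)Cl2 (20 mol %), AsPh3 (20 mol %), Cs2CO3 (3 equiv), DMF/THF/H2O, rt, final concentration 1 mM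
Reagents that add atoms: none
Why: 9-BBN adds to the monosubstituted C8=C9 alkene with boron on C9 and leaves the trisubstituted vinyl iodide, the senecioate alkene, the esters and the epoxide alone; zerovalent palladium then inserts into the C10–I bond with retention, the base-activated C9 borate transmetalates, and reductive elimination from the eleven-membered palladacycle forms C9–C10. The closest known reaction type is the intramolecular B-alkyl Suzuki–Miyaura macrocyclisation. The ten-membered ring closes end to end, with the C1=C10 alkene ending up inside the ring (endo with respect to that alkene). No stereocentre is created: C3 to C7 are carried in unchanged, and the E geometry at C1=C10 is kept because oxidative addition and reductive elimination are both stereoretentive. The step needs ring closure to outrun dimerisation, β-hydride elimination and ester hydrolysis; slow addition at high dilution, the wide-bite-angle dppf ligand with AsPh3, a carbonate base at room temperature, and the bend that the trans epoxide and the C7 branch impose on the chain should secure this.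

Compound list
1 | (E)-4-acetoxy-2-methylbut-2-enal | CC(=O)OC/C=C(\C)C=O | starting material
2 | allenylboronic acid pinacol ester, 4,4,5,5-tetramethyl-2-(propa-1,2-dien-1-yl)-1,3,2-dioxaborolane | C=C=CB1OC(C)(C)C(C)(C)O1 | starting material
3 | (2E,4S)-3-methyl-4-[(4,4,5,5-tetramethyl-1,3,2-dioxaborolan-2-yl)oxy]hept-2-en-6-yn-1-yl acetate (pinacol borate ester of 4) | CC(=O)OC/C=C(\C)[C@@H](OB1OC(C)(C)C(C)(C)O1)CC#C | intermediate
4 | (2E,4S)-4-hydroxy-3-methylhept-2-en-6-yn-1-yl acetate | CC(=O)OC/C=C(\C)[C@@H](O)CC#C | intermediate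
5 | (2E,4S)-4-[(tert-butyldimethylsilyl)oxy]-3-methylhept-2-en-6-yn-1-yl acetate | CC(=O)OC/C=C(\C)[C@@H](O[Si](C)(C)C(C)(C)C)CC#C | intermediate
6 | (2E,4S)-4-[(tert-butyldimethylsilyl)oxy]-3-methylhept-2-en-6-yn-1-ol | OC/C=C(\C)[C@@H](O[Si](C)(C)C(C)(C)C)CC#C | intermediate
7 | dilithium salt of 6 (lithium alkoxide at O6, lithium acetylide at C10) | [Li+].[Li+].[O-]C/C=C(\C)[C@@H](O[Si](C)(C)C(C)(C)C)CC#[C-] | intermediate
8 | (2E,4S)-4-[(tert-butyldimethylsilyl)oxy]-3-methyloct-2-en-6-yn-1-ol | OC/C=C(\C)[C@@H](O[Si](C)(C)C(C)(C)C)CC#CC | intermediate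
9 | (E)-alkenylzirconocene chloride from 8, with Cp2Zr(Cl) on C10 (trans to C2) and O6 bound as a Cp2Zr(Cl) alkoxide | Cl[Zr](C1C=CC=C1)(C1C=CC=C1)OC/C=C(\C)[C@@H](O[Si](C)(C)C(C)(C)C)C/C=C(\C)[Zr](Cl)(C1C=CC=C1)C1C=CC=C1 | intermediate
10 | (2E,4S,6E)-4-[(tert-butyldimethylsilyl)oxy]-7-iodo-3-methylocta-2,6-dien-1-ol | OC/C=C(\C)[C@@H](O[Si](C)(C)C(C)(C)C)C/C=C(\C)I | intermediate
11 | [(2R,3S)-3-{(1S,3E)-1-[(tert-butyldimethylsilyl)oxy]-4-iodopent-3-en-1-yl}-3-methyloxiran-2-yl]methanol | OC[C@H]1O[C@]1(C)[C@@H](O[Si](C)(C)C(C)(C)C)C/C=C(\C)I | intermediate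
12 | (2S,3S)-3-{(1S,3E)-1-[(tert-butyldimethylsilyl)oxy]-4-iodopent-3-en-1-yl}-3-methyloxirane-2-carbaldehyde | O=C[C@H]1O[C@]1(C)[C@@H](O[Si](C)(C)C(C)(C)C)C/C=C(\C)I | intermediate
13 | trans-4-methylpent-2-ene | C/C=C/C(C)C | starting material
14 | (E)-4-methylpent-2-en-1-ylpotassium | [K+].[CH2-]/C=C/C(C)C | intermediate
15 | potassium methoxy[(E)-4-methylpent-2-en-1-yl]bis(isopinocampheyl)borate (isopinocampheyl groups from (−)-α-pinene) | [K+].CO[B-](C/C=C/C(C)C)([C@H]1C[C@H]2C[C@@H]([C@@H]1C)C2(C)C)[C@H]1C[C@H]2C[C@@H]([C@@H]1C)C2(C)C | intermediate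
16 | [(E)-4-methylpent-2-en-1-yl]bis(isopinocampheyl)borane (isopinocampheyl groups from (−)-α-pinene) | CC(C)/C=C/CB([C@H]1C[C@H]2C[C@@H]([C@@H]1C)C2(C)C)[C@H]1C[C@H]2C[C@@H]([C@@H]1C)C2(C)C | intermediate
17 | bis(isopinocampheyl)borinate of 18 (B–O bond at O6) | B(O[C@H]([C@@H](C=C)C(C)C)[C@H]1O[C@]1(C)[C@@H](O[Si](C)(C)C(C)(C)C)C/C=C(\C)I)([C@H]1C[C@H]2C[C@@H]([C@@H]1C)C2(C)C)[C@H]1C[C@H]2C[C@@H]([C@@H]1C)C2(C)C | intermediate
18 | (1R,2R)-1-[(2R,3S)-3-{(1S,3E)-1-[(tert-butyldimethylsilyl)oxy]-4-iodopent-3-en-1-yl}-3-methyloxiran-2-yl]-2-(propan-2-yl)but-3-en-1-ol | O[C@H]([C@@H](C=C)C(C)C)[C@H]1O[C@]1(C)[C@@H](O[Si](C)(C)C(C)(C)C)C/C=C(\C)I | intermediate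
19 | (1R,2R)-1-[(2R,3S)-3-{(1S,3E)-1-[(tert-butyldimethylsilyl)oxy]-4-iodopent-3-en-1-yl}-3-methyloxiran-2-yl]-2-(propan-2-yl)but-3-en-1-yl acetate | CC(=O)O[C@H]([C@@H](C=C)C(C)C)[C@H]1O[C@]1(C)[C@@H](O[Si](C)(C)C(C)(C)C)C/C=C(\C)I | intermediate
20 | (1R,2R)-1-{(2R,3R)-3-[(1S,3E)-1-hydroxy-4-iodopent-3-en-1-yl]-3-methyloxiran-2-yl}-2-(propan-2-yl)but-3-en-1-yl acetate | CC(=O)O[C@H]([C@@H](C=C)C(C)C)[C@H]1O[C@]1(C)[C@@H](O)C/C=C(\C)I | intermediate
21 | 3-methylbut-2-enoyl chloride (senecioyl chloride) | CC(C)=CC(Cl)=O | starting material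
22 | (1S,3E)-1-{(2R,3R)-3-[(1R,2R)-1-(acetyloxy)-2-(propan-2-yl)but-3-en-1-yl]-2-methyloxiran-2-yl}-4-iodopent-3-en-1-yl 3-methylbut-2-enoate (cyclisation precursor) | CC(=O)O[C@H]([C@@H](C=C)C(C)C)[C@H]1O[C@]1(C)[C@@H](OC(=O)C=C(C)C)C/C=C(\C)I | intermediate
23 | (1S,3E)-1-{(2R,3R)-3-[(1R,2S)-1-(acetyloxy)-4-(9-borabicyclo[3.3.1]nonan-9-yl)-2-(propan-2-yl)butyl]-2-methyloxiran-2-yl}-4-iodopent-3-en-1-yl 3-methylbut-2-enoate | CC(=O)O[C@H]([C@@H](CCB1C2CCCC1CCC2)C(C)C)[C@H]1O[C@]1(C)[C@@H](OC(=O)C=C(C)C)C/C=C(\C)I | intermediate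
24 | (1R,2S,4E,8S,9R,10R)-9-(acetyloxy)-1,5-dimethyl-8-(propan-2-yl)-11-oxabicyclo[8.1.0]undec-4-en-2-yl 3-methylbut-2-enoate (CNP0267399.1) | CC(=O)O[C@H]1[C@H]2O[C@]2(C)[C@@H](OC(=O)C=C(C)C)C/C=C(\C)CC[C@H]1C(C)C | target

Total step count: 12.
Longest linear sequence: 12 steps, from 1 to 24; 2, 13 and 21 enter as purchased materials.

Steps most likely to fail

Step 12. Transmetalation of the C9 borate may be too slow at high dilution, so that protodeboronation, β-hydride elimination from the alkylpalladium species or intermolecular coupling to dimers and oligomers outruns closure of the strained ten-membered ring; the aqueous base may also slowly cleave the esters. The fallback closes the same C9–C10 bond by an intramolecular Negishi coupling, which needs no base and transmetalates faster. It sets out from 22: hydroboration with 9-BBN (through 23) and oxidation with NaBO3·4H2O would give the C9 primary alcohol F1; I2, PPh3 and imidazole in CH2Cl2 at 0 °C would convert it into the C9 primary iodide F2; zinc dust activated with LiCl in THF at 25 °C should insert into the alkyl C–I bond only and give the C9 alkylzinc iodide F3. Slow addition of F3 to Pd2(dba)3 and P(2-furyl)3 in THF/NMP would then close the ring, and the fallback comes back to the route at 24.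

Step 8. The allylpotassium may lose its E geometry before it is trapped on boron, which would give the 6,7-syn isomer; the borane may attack the wrong face of the epoxy aldehyde; and BF3·OEt2 may open the epoxide. The fallback replaces the stoichiometric chiral borane by an isolable, geometrically defined boronate and a chiral Brønsted acid. It sets out from 12: (E)-4-methylpent-2-en-1-ylboronic acid pinacol ester F4 would be made from (E)-4-methylpent-2-en-1-yl acetate and B2pin2 with Pd2(dba)3 in DMSO (Miyaura allylic borylation) and added to 12 with (R)-TRIP (5 mol %) and 4 Å MS in toluene at −30 °C. The chair transition state again gives the 6,7-anti relationship and the catalyst is expected to select the Re face. The adduct forms as the pinacol borate ester F5, whose hydrolysis on work-up brings the fallback back to the route at 18.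

Step 5. Zirconium may settle on C1 instead of C10, or equilibration to the C10 isomer may stay incomplete, and the regioisomeric iodide could not be corrected later. The fallback fixes the regiochemistry with silicon. It sets out from 6, before the methylation:
- Double deprotonation and silylation (n-BuLi, 2.1 equiv; Me3SiCl, 2.2 equiv; THF, −78 °C → rt) would give the O,C-bis(trimethylsilyl) compound F6, whose O–Si bond is cleaved by citric acid in MeOH to leave the C-silylated alkynol F7.
- i-Bu2AlH (3 equiv) in heptane at 50 °C adds H and Al trans, with aluminium on the silicon-bearing C10, to give the alkenylalane F8; MeLi converts it into the lithium alkenyl(methyl)aluminate F9, and MeI methylates C10 with retention to give the (E)-vinylsilane F10.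
- Iododesilylation of F10 with N-iodosuccinimide in hexafluoroisopropanol at 0 °C, with retention, comes back to the route at 10.

Further compounds
F1 | step 12 | (1S,3E)-1-{(2R,3R)-3-[(1R,2S)-1-(acetyloxy)-4-hydroxy-2-(propan-2-yl)butyl]-2-methyloxiran-2-yl}-4-iodopent-3-en-1-yl 3-methylbut-2-enoate | CC(=O)O[C@H]([C@@H](CCO)C(C)C)[C@H]1O[C@]1(C)[C@@H](OC(=O)C=C(C)C)C/C=C(\C)I
F2 | step 12 | (1S,3E)-1-{(2R,3R)-3-[(1R,2S)-1-(acetyloxy)-4-iodo-2-(propan-2-yl)butyl]-2-methyloxiran-2-yl}-4-iodopent-3-en-1-yl 3-methylbut-2-enoate | CC(=O)O[C@H]([C@@H](CCI)C(C)C)[C@H]1O[C@]1(C)[C@@H](OC(=O)C=C(C)C)C/C=C(\C)I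
F3 | step 12 | C9 alkylzinc iodide derived from F2 | CC(=O)O[C@H]([C@@H](CC[Zn]I)C(C)C)[C@H]1O[C@]1(C)[C@@H](OC(=O)C=C(C)C)C/C=C(\C)I
F4 | step 8 | (E)-4,4,5,5-tetramethyl-2-(4-methylpent-2-en-1-yl)-1,3,2-dioxaborolane | CC(C)/C=C/CB1OC(C)(C)C(C)(C)O1
F5 | step 8 | pinacol borate ester of 18 (B–O bond at O6) | CC1(C)OB(O[C@H]([C@@H](C=C)C(C)C)[C@H]2O[C@]2(C)[C@@H](O[Si](C)(C)C(C)(C)C)C/C=C(\C)I)OC1(C)C
F6 | step 5 | O,C-bis(trimethylsilyl) derivative of 6 | C[Si](C)(C)OC/C=C(\C)[C@@H](O[Si](C)(C)C(C)(C)C)CC#C[Si](C)(C)C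
F7 | step 5 | (2E,4S)-4-[(tert-butyldimethylsilyl)oxy]-3-methyl-7-(trimethylsilyl)hept-2-en-6-yn-1-ol | OC/C=C(\C)[C@@H](O[Si](C)(C)C(C)(C)C)CC#C[Si](C)(C)C
F8 | step 5 | alkenyl(diisobutyl)alane from F7, aluminium on C10 cis to C2, O6 as diisobutylaluminium alkoxide | CC(C)C[Al](CC(C)C)OC/C=C(\C)[C@@H](O[Si](C)(C)C(C)(C)C)C/C=C(\[Al](CC(C)C)CC(C)C)[Si](C)(C)C
F9 | step 5 | lithium alkenyl(methyl)diisobutylaluminate from F8 | [Li+].CC(C)C[Al](CC(C)C)OC/C=C(\C)[C@@H](O[Si](C)(C)C(C)(C)C)C/C=C(\[Al-](C)(CC(C)C)CC(C)C)[Si](C)(C)C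
F10 | step 5 | (2E,4S,6E)-4-[(tert-butyldimethylsilyl)oxy]-3-methyl-7-(trimethylsilyl)octa-2,6-dien-1-ol | OC/C=C(\C)[C@@H](O[Si](C)(C)C(C)(C)C)C/C=C(\C)[Si](C)(C)C
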